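**Assumption:** 2,4,6-tribromo-1H-indole is planar and has no stereocentre, so "single enantiomer" needs no stereocontrol; the route only has to place the three bromines correctly.

## Retrosynthetic overview

1. 7 ⇒ 6: the N1–C2 bond is closed last by a chemoselective Pd-catalysed intramolecular amination of an o-(2,2-dibromovinyl)aniline. One vinylic Br is the leaving group and the other becomes the C2–Br, so no preformed indole or oxindole is brominated.
2. 6 ⇒ 5 (nitro reduction) ⇒ 4 (Ramirez dibromo-olefination; CBr4 supplies C2 and its bromine).
3. 4 ⇒ 2 (Leimgruber–Batcho enamine, then periodate cleavage) ⇒ 1 (regioselective ring bromination).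
4. Ring order: the benzene ring is bought with one Br in place; the pyrrole ring is the only ring formed, in the final step.

## Route

Step 1
Reactants: 1 4-bromo-2-nitrotoluene (4-bromo-1-methyl-2-nitrobenzene)
Product: 2 1,5-dibromo-2-methyl-3-nitrobenzene (2,4-dibromo-6-nitrotoluene)
Conditions: NBS (1.1 equiv), conc. H2SO4, 60 °C
Reagents that add atoms: N-bromosuccinimide, O=C1CCC(=O)N1Br
Why: Electrophilic aromatic bromination with NBS activated by sulfuric acid goes to C6, the only free position that is ortho to the activating methyl group and meta to the nitro group, whereas C3 and C5 are ortho or para to NO2 and are strongly deactivated.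

Step 2
Reactants: 2 1,5-dibromo-2-methyl-3-nitrobenzene
Product: 4 2,4-dibromo-6-nitrobenzaldehyde, via enamine 3 (not isolated)
Conditions: DMF-DMA (3 equiv), DMF, 110 °C; concentrate; then NaIO4 (3 equiv), THF/H2O 1:1, 0 °C to rt
Reagents that add atoms: N,N-dimethylformamide dimethyl acetal, COC(OC)N(C)C (adds the CH–NMe2 unit of 3); sodium periodate, [Na+].[O-]I(=O)(=O)=O (adds the aldehyde oxygen of 4)
Why: Leimgruber–Batcho enamine formation works because the methyl group is acidified by the ortho-nitro group and two bromines, and the electron-rich enamine C=C bond is then cleaved oxidatively by periodate to the aldehyde without touching the aryl bromides or the nitro group.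

Step 3
Reactants: 4 2,4-dibromo-6-nitrobenzaldehyde
Product: 5 1,5-dibromo-2-(2,2-dibromoethenyl)-3-nitrobenzene
Conditions: CBr4 (1.5 equiv), PPh3 (3 equiv), CH2Cl2, 0 °C to rt
Reagents that add atoms: carbon tetrabromide, BrC(Br)(Br)Br
Why: Ramirez dibromo-olefination (first stage of the Corey–Fuchs sequence) proceeds through the Wittig reaction of Ph3P=CBr2 generated in the flask, and electron-poor o-nitrobenzaldehydes are good substrates for it.

Step 4
Reactants: 5 1,5-dibromo-2-(2,2-dibromoethenyl)-3-nitrobenzene
Product: 6 3,5-dibromo-2-(2,2-dibromoethenyl)aniline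
Conditions: Fe powder (5 equiv), AcOH/EtOH 1:1, 80 °C
Reagents that add atoms: none
Why: Béchamp-type dissolving-metal reduction with iron in acetic acid reduces the nitro group by electron transfer and leaves aryl and vinyl C–Br bonds intact, unlike catalytic hydrogenation.

Step 5
Reactants: 6 3,5-dibromo-2-(2,2-dibromoethenyl)aniline
Product: 7 2,4,6-tribromo-1H-indole
Conditions: Pd(P(t-Bu)3)2 (5 mol%), K3PO4 (2 equiv), toluene (0.05 M), 100 °C, Ar; filter through Et3N-deactivated silica
Reagents that add atoms: none
Why: This is an intramolecular Buchwald–Hartwig amination (N-vinylation of a gem-dibromoolefin) in which only oxidative addition of zerovalent palladium into the vinylic C–Br bond cis to the aryl ring can be trapped by the ortho-NH2 through a six-membered amido-palladacycle that reductively eliminates the N1–C2 bond, while insertion into the other C–Br bonds, including the product C2–Br, is reversible with the bulky P(t-Bu)3 ligand and is unproductive with the weak base at high dilution, so the second vinylic bromine survives as the C2–Br.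

## Compound list

1 | 4-bromo-1-methyl-2-nitrobenzene (4-bromo-2-nitrotoluene) | Cc1ccc(Br)cc1[N+](=O)[O-] | starting material
2 | 1,5-dibromo-2-methyl-3-nitrobenzene (2,4-dibromo-6-nitrotoluene) | Cc1c(Br)cc(Br)cc1[N+](=O)[O-] | intermediate
3 | (E)-2-(2,4-dibromo-6-nitrophenyl)-N,N-dimethylethen-1-amine | CN(C)/C=C/c1c(Br)cc(Br)cc1[N+](=O)[O-] | intermediate
4 | 2,4-dibromo-6-nitrobenzaldehyde | O=Cc1c(Br)cc(Br)cc1[N+](=O)[O-] | intermediate
5 | 1,5-dibromo-2-(2,2-dibromoethenyl)-3-nitrobenzene | BrC(Br)=Cc1c(Br)cc(Br)cc1[N+](=O)[O-] | intermediate
6 | 3,5-dibromo-2-(2,2-dibromoethenyl)aniline | Nc1cc(Br)cc(Br)c1C=C(Br)Br | intermediate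
7 | 2,4,6-tribromo-1H-indole | Brc1cc(Br)c2cc(Br)[nH]c2c1 | target

## Step count and risks

Total step count: 5. Longest linear sequence: 5 steps (1 → 7).

**Step 5 (highest risk).** Four C–Br bonds compete for zerovalent palladium, so intermolecular N-arylation, oligomers or catalyst arrest at the product C2–Br are possible, and the free N–H 2-bromoindole is acid- and light-sensitive. The fallback drops the transition metal and closes the ring by an anionic cyclisation; it sets out from compound 6 and comes back to the route at compound 7. Compound 6 is mesylated (MsCl, pyridine, CH2Cl2, 0 °C) to N-[3,5-dibromo-2-(2,2-dibromoethenyl)phenyl]methanesulfonamide F1. Its sulfonamide anion (Cs2CO3, DMSO, 80 °C) closes onto the dibromovinyl group, either by E2 loss of HBr to the bromoalkyne and 5-endo-dig attack or by addition–elimination, and gives 2,4,6-tribromo-1-(methylsulfonyl)-1H-indole F2. The sulfonyl group is then removed from the electron-poor indole nitrogen (KOH, MeOH/THF/H2O, 40 °C) to give 7.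

**Step 2.** The methyl group is flanked by Br and NO2, so enamine formation can be slow, and the periodate cleavage can stall or over-oxidise. The fallback functionalises the benzylic position by a radical path; it sets out from compound 2 and comes back at compound 4. Wohl–Ziegler bromination (NBS, AIBN, PhCF3, 85 °C) gives 1,5-dibromo-2-(bromomethyl)-3-nitrobenzene F3, and a Kornblum-type oxidation with N-methylmorpholine N-oxide (4 Å MS, MeCN, rt) turns it into aldehyde 4.

**Step 3.** The aldehyde sits between Br and NO2, so the bulky ylide may add slowly and the excess phosphine may attack the nitro group on prolonged reaction. The fallback builds the C=CBr2 unit without phosphorus; it sets out from compound 4 and comes back at compound 5. Hydrazine hydrate (EtOH, rt, excess to suppress azine) gives (E)-(2,4-dibromo-6-nitrobenzylidene)hydrazine F4. Copper-catalysed olefination of this N-unsubstituted hydrazone with CBr4 (CuCl 10 mol%, aq NH3, DMSO, rt) then gives 5 with loss of nitrogen.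

## Further compounds

F1 | step 5 | N-[3,5-dibromo-2-(2,2-dibromoethenyl)phenyl]methanesulfonamide | CS(=O)(=O)Nc1cc(Br)cc(Br)c1C=C(Br)Br
F2 | step 5 | 2,4,6-tribromo-1-(methylsulfonyl)-1H-indole | CS(=O)(=O)n1c(Br)cc2c(Br)cc(Br)cc21
F3 | step 2 | 1,5-dibromo-2-(bromomethyl)-3-nitrobenzene | BrCc1c(Br)cc(Br)cc1[N+](=O)[O-]
F4 | step 3 | (E)-(2,4-dibromo-6-nitrobenzylidene)hydrazine | N/N=C/c1c(Br)cc(Br)cc1[N+](=O)[O-]
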